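Numbering used throughout: oxane O1, C2 (guaiacyl-bearing), C3, C4 (carbinol), C5, C6; side chain C1'(OH)–C2'H2–aryl. Compounds 1–15 are those defined in the steps.

## Analysis of the target

The target is a 2,4,6-trisubstituted oxane with a 4-hydroxy-3-methoxyphenyl ring at C2, a free hydroxyl at C4 and a 1-hydroxy-2-(4-hydroxyphenyl)ethyl chain at C6. It has four stereocentres, all (S). The C2 and C6 substituents are trans across the ring oxygen, the C4 hydroxyl is cis to the C2 aryl group, and the C6–O1 and C1'–OH bonds are syn (threo). The 2,6-trans arrangement forces one large group into an axial position, so any step that lets the ring open and reclose (oxa-Michael equilibration of a β-alkoxy ketone, ionisation at C2) drifts towards the cis isomer. C2 is a benzylic ether carbon para to a phenolic oxygen, which makes the C2–O1 bond sensitive to acid and a possible site of hydrogenolysis. Two phenols and two secondary alcohols must therefore be unveiled at the end under neutral conditions. The difficulty lies less in connectivity than in controlling C2 and C4 on a ring with little conformational bias. The strategy rests on the fact that C6–C1'–C2'–aryl, with its oxygen at C1', is the skeleton of L-tyrosine with nitrogen exchanged for oxygen. The C1' centre can be bought, and its oxygen can serve as a chelating handle that sets C6 in the step that also builds the ring.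

## Retrosynthetic reasoning

**15 to 14.** The three O–H bonds of the two phenols and of C1'–OH are traced back to benzyl ethers. A benzyl ether is needed at C1' for chelation, and using the same group on both phenols lets one neutral hydrogenolysis finish the synthesis. The forward step must cleave three exocyclic O–CH2Ph bonds without touching the endocyclic benzylic C2–O1 bond.

**14 to 13.** The C4–H bond is cut, leading back to the oxan-4-one. The ketone is what the ring-forming chemistry delivers, and it places the last stereocentre in a single hydride addition. The forward step must deliver hydride to the ring face that carries the C6 chain, so that the hydroxyl ends up cis to the aryl group.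

**13 to 11 and 12.** The C2–aryl bond is cut. Enone 11 has its electrophilic β-carbon at C2, so the whole guaiacyl ring arrives convergently as boronic acid 12. Cutting here rather than at O1–C2 or O1–C6 matters: ring closure through an oxygen nucleophile would equilibrate to the cis isomer, whereas carbon addition to the enone is kinetic and is expected to be trans-selective. The forward step must add the aryl group anti to the C6 chain and must not let the product equilibrate.

**11 to 8 and 9 (key disconnection).** The C5–C6 and O1–C2 bonds are cut in a retro-hetero-Diels–Alder sense. The aldehyde carbonyl of 8 supplies C6 and O1; diene 9 supplies C2–C5 with the oxygen already on C4. One step thus gives the ring, the C6 stereocentre and the enone needed for the C2 arylation. The forward step must choose one carbonyl face of 8, which a magnesium chelate between the aldehyde oxygen and the C1' benzyloxy oxygen should enforce.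

**8 to 1.** Only functional-group changes remain: aldehyde from methyl ester 6 (partial reduction), benzyl ethers from diol ester 5, ester from acid 4, and the C1'–O bond of 4 from the C–N bond of L-tyrosine 1 with retention. No C–C bond is made before the key step, so the risk of the route sits there.

## Alternatives that were turned down

**Alternative 1:** Ireland–Claisen chirality transfer from a dioxanone.
- **Disconnection and key step.** The C5–C6 bond is formed by a [3,3] shift. O-Silylation of the lactone enolate of cis-dioxanone A1 triggers rearrangement through the boat imposed by the ring, breaking the allylic C–O bond and giving the trans dihydropyran acid A2.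
- **For.** The 2,6-trans relationship is transferred stereospecifically and cannot equilibrate, since no β-alkoxy ketone appears. On this point it is stronger than the chosen route, whose C2 centre depends on a kinetic conjugate addition.
- **Against.** A2 has neither the C4 oxygen nor the C1' centre. Hydration of the C3=C4 alkene must occur at C4 and on one face, but hydroboration next to the oxygen-bearing benzylic C2 tends to put boron on C3 and has weak facial bias. C1' must be built from the carboxyl group by ketone formation and a Felkin–Anh-selective reduction, since chelation would give the anti isomer. A1 itself takes several steps to assemble.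
- **Comparison.** Roughly twice the step count, with three centres still set by separate operations. The chosen route buys C1', sets C6 during ring formation and brings the C4 oxygen in with the diene.

**Alternative 2:** Nitrile oxide cycloaddition as an aldol surrogate.
- **Disconnection and key step.** C4–C5 and a temporary O–C6 bond are formed. Aldoxime A3 is dehydrogenated in the flask to nitrile oxide A4, which adds to the terminal alkene of allylic benzyl ether A5 to give the erythro isoxazoline A6 (inside-alkoxy control).
- **For.** The route is convergent and the isoxazoline is a robust masked aldol. After N–O cleavage the C4 carbonyl sits next to a free C6 hydroxyl, so C4 can be set by hydroxyl-directed 1,3-reduction. That is a more reliable way to fix C4 than the conformation-dependent hydride delivery of the chosen route, and the point is conceded.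
- **Against.** Inside-alkoxy selectivity for a simple allylic benzyl ether is usually only moderate. The erythro outcome gives C6 an oxygen of the wrong configuration for O1, so the oxane must be closed by SN2 attack of the C2 oxygen on an activated C6 carbinol with inversion. That centre is secondary and flanked by the C1' ether, so displacement is slow and elimination-prone, and it requires the C4 and C6 hydroxyls to be differentiated first. Ionisation at the electron-rich C2 would scramble that centre. N–O cleavage by hydrogenolysis would attack the benzyl ethers, so Mo(CO)6 would be needed.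
- **Comparison.** About twice as long (two fragment syntheses plus cleavage, reduction, protection, activation, cyclisation). The chosen route makes ring and C6 together and needs no acyclic displacement.

**Alternative 3:** Dithiane anion-relay linchpin.
- **Disconnection and key step.** C3–C4 and C4–C5 are formed at a C4 acyl-anion equivalent. Lithiated silyl dithiane A7 opens aryl epoxide A8 at C3; a 1,4-Brook shift moves silicon to the C2 oxygen and regenerates the carbanion, which opens epoxide A9 at C5 to give A10.
- **For.** This is the most convergent plan: two C–C bonds and the whole heptane chain in one flask. The C2 and C6 oxygens emerge already differentiated, and both carbinol centres come from preformed epoxides. In convergence it beats the chosen route.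
- **Against.** A8 is a 4-alkoxy-3-methoxystyrene oxide, a class that ionises and rearranges easily and that nucleophiles open at both the terminal and the benzylic carbon. A9 must be made diastereomerically pure in the anti series. Ring closure again needs inversion at C6 next to the C1' ether. The dithiane must be removed in the presence of two electron-rich arenes, and the C4 reduction problem remains unchanged.
- **Comparison.** Longer overall, with its main hazards in the fragments and in the cyclisation. The chosen route uses stable, purchasable partners and reaches the ring in one step from the aldehyde.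

Key step: step 5

Remark: the target is read as the (2S,4S,6S,1'S) isomer (2,6-trans, C4–OH cis to the C2 aryl group, C6–O1 and C1'–OH syn); quantities in the Conditions lines are indicative.

## Route

Step 1
Reactants: 1 L-tyrosine, (2S)-2-amino-3-(4-hydroxyphenyl)propanoic acid
Product: 4 (2S)-2-hydroxy-3-(4-hydroxyphenyl)propanoic acid, via diazonium carboxylate 2 (not isolated), via α-lactone 3 (not isolated)
Conditions: NaNO2 (1.5 equiv), 1 M aq. H2SO4, 0 °C → rt
Reagents that add atoms: water, O
Why: Diazotisation of an α-amino acid in aqueous acid proceeds with net retention by double inversion: the carboxylate of 2 expels N2 to give α-lactone 3 (first inversion) and water opens 3 at the α-carbon (second inversion), so the (S) centre of 1 becomes the (S) carbinol of 4, the future C1'. Nitrite is added slowly at 0 °C to keep C-nitrosation of the phenol ring minor.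

Step 2
Reactants: 4 (2S)-2-hydroxy-3-(4-hydroxyphenyl)propanoic acid
Product: 5 methyl (2S)-2-hydroxy-3-(4-hydroxyphenyl)propanoate
Conditions: MeOH, cat. H2SO4, reflux
Reagents that add atoms: methanol, CO
Why: Fischer esterification under acid catalysis; the phenol and the secondary alcohol are untouched and the stereocentre is not enolised under these conditions.

Step 3
Reactants: 5 methyl (2S)-2-hydroxy-3-(4-hydroxyphenyl)propanoate
Product: 6 methyl (2S)-2-(benzyloxy)-3-[4-(benzyloxy)phenyl]propanoate
Conditions: BnBr (2.5 equiv), Ag2O (2.2 equiv), CH2Cl2, rt, dark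
Reagents that add atoms: benzyl bromide, BrCc1ccccc1
Why: Williamson-type O-benzylation promoted by Ag2O alkylates both the phenol and the α-hydroxy ester hydroxyl without a strong base, so the ester α-carbon (C1') is not enolised and keeps its configuration. The benzyl ether at C1' is the chelating group the key step needs.

Step 4
Reactants: 6 methyl (2S)-2-(benzyloxy)-3-[4-(benzyloxy)phenyl]propanoate
Product: 8 (2S)-2-(benzyloxy)-3-[4-(benzyloxy)phenyl]propanal, via aluminium hemiacetal 7 (not isolated)
Conditions: i-Bu2AlH (1.1 equiv), CH2Cl2, −78 °C; then MeOH, aq. potassium sodium tartrate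
Reagents that add atoms: none
Why: Partial reduction of an α-alkoxy ester with i-Bu2AlH: the chelated tetrahedral intermediate 7 is stable at −78 °C and releases the aldehyde only on hydrolytic work-up, which limits over-reduction. Aldehyde 8 is configurationally labile and is used crude and at once.

Step 5
Reactants: 8 (2S)-2-(benzyloxy)-3-[4-(benzyloxy)phenyl]propanal; 9 trans-1-methoxy-3-(trimethylsilyloxy)buta-1,3-diene
Product: 11 (2S)-2-[(1S)-1-(benzyloxy)-2-[4-(benzyloxy)phenyl]ethyl]-2,3-dihydro-4H-pyran-4-one, via silyl enol ether cycloadduct 10 (not isolated)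
Conditions: MgBr2·OEt2 (1.5 equiv), CH2Cl2, −78 → −20 °C; then TFA, 0 °C
Reagents that add atoms: none
Why: This is the Lewis-acid-promoted hetero-Diels–Alder cyclocondensation of an aldehyde with a 1-alkoxy-3-silyloxy diene, the established route to 2-substituted 2,3-dihydro-4H-pyran-4-ones, run here under chelation control. MgBr2 binds the carbonyl oxygen and the α-benzyloxy oxygen of 8 in a five-membered chelate, which fixes the C1'–C6 rotamer so that the CH2-aryl arm covers one carbonyl face and only the small hydrogen lies on the other. The nucleophilic C4 terminus of 9 bonds to the carbonyl carbon on that open face (C5–C6) and the carbonyl oxygen bonds to the methoxy-bearing carbon (O1–C2), either in one asynchronous [4+2] event or as a Mukaiyama aldol addition followed by closure; both paths pass through the same chelate and give the same C6 configuration. The oxane ring is thus closed by [4+2] cycloaddition (in the stepwise limit by 6-endo attack of the C6 oxygen on the β-methoxy enone), and TFA converts 10 into enone 11 by desilylation and β-elimination of methanol. The one new stereocentre, C6, is controlled by the purchased C1' centre through the chelate and should emerge syn to the C1' oxygen, i.e. (S). The only selectivity the step needs is this diastereofacial one; it is secured by the benzyl ether, a good donor for magnesium where a silyl ether would not be, and by the non-coordinating solvent. Regiochemistry follows from the polarity of the diene, and the acetal centre of 10 is irrelevant because it is lost on elimination.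

Step 6
Reactants: 11 (2S)-2-[(1S)-1-(benzyloxy)-2-[4-(benzyloxy)phenyl]ethyl]-2,3-dihydro-4H-pyran-4-one; 12 [4-(benzyloxy)-3-methoxyphenyl]boronic acid
Product: 13 (2S,6S)-2-[4-(benzyloxy)-3-methoxyphenyl]-6-[(1S)-1-(benzyloxy)-2-[4-(benzyloxy)phenyl]ethyl]oxan-4-one
Conditions: 12 (2 equiv), Pd(O2CCF3)2 (10 mol %), 2,2'-bipyridine (12 mol %), NH4PF6 (30 mol %), H2O (5 equiv), ClCH2CH2Cl, 40–50 °C
Reagents that add atoms: none
Why: Conjugate addition of an arylboronic acid to a cyclic β-alkoxy enone catalysed by a cationic bipyridine complex of divalent palladium (transmetalation, syn carbopalladation of C2=C3, protonolysis of the palladium enolate; the metal stays divalent). The aryl group is delivered to C2 along the axial trajectory of the half-chair, on the face opposite the pseudo-equatorial C6 side chain, which sets C2 as (S), trans to C6. The kinetic trans ketone can drift to the cis isomer by retro-oxa-Michael ring opening, so it is worked up neutral and reduced without delay.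

Step 7
Reactants: 13 (2S,6S)-2-[4-(benzyloxy)-3-methoxyphenyl]-6-[(1S)-1-(benzyloxy)-2-[4-(benzyloxy)phenyl]ethyl]oxan-4-one
Product: 14 (2S,4S,6S)-2-[4-(benzyloxy)-3-methoxyphenyl]-6-[(1S)-1-(benzyloxy)-2-[4-(benzyloxy)phenyl]ethyl]oxan-4-ol
Conditions: Li[HB(s-Bu)3] (1.3 equiv), THF, −78 °C; then H2O
Reagents that add atoms: none
Why: Equatorial attack of a bulky trialkylborohydride on a cyclic ketone: 13 is expected to react through the chair with the flat C2 aryl group axial and the α-branched C6 side chain equatorial, in which the axial approach to C4 is shielded by the aryl ring. Hydride should therefore enter from the side-chain face and the hydroxyl emerge cis to the aryl group, (4S); the product then relaxes to the chair with aryl and hydroxyl equatorial.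

Step 8
Reactants: 14 (2S,4S,6S)-2-[4-(benzyloxy)-3-methoxyphenyl]-6-[(1S)-1-(benzyloxy)-2-[4-(benzyloxy)phenyl]ethyl]oxan-4-ol
Product: 15 (2S,4S,6S)-2-(4-hydroxy-3-methoxyphenyl)-6-[(1S)-1-hydroxy-2-(4-hydroxyphenyl)ethyl]oxan-4-ol
Conditions: H2 (1 atm), 10% Pd/C, EtOAc–EtOH, rt
Reagents that add atoms: none
Why: Catalytic hydrogenolysis of two aryl benzyl ethers and one secondary alkyl benzyl ether under neutral conditions, which spares the acid-labile trans C2 centre. The endocyclic C2–O1 bond, a secondary benzylic dialkyl ether held in a ring, is cleaved much more slowly than exocyclic O-benzyl groups (as in the debenzylation of aryl C-glycosides), and the reaction is stopped once three equivalents of H2 are taken up.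

## Compound list

1 | L-tyrosine, (2S)-2-amino-3-(4-hydroxyphenyl)propanoic acid | N[C@@H](Cc1ccc(O)cc1)C(=O)O | starting material
2 | (2S)-2-diazonio-3-(4-hydroxyphenyl)propanoate | N#[N+][C@@H](Cc1ccc(O)cc1)C(=O)[O-] | intermediate
3 | (3R)-3-[(4-hydroxyphenyl)methyl]oxiran-2-one | O=C1O[C@@H]1Cc1ccc(O)cc1 | intermediate
4 | (2S)-2-hydroxy-3-(4-hydroxyphenyl)propanoic acid | O[C@@H](Cc1ccc(O)cc1)C(=O)O | intermediate
5 | methyl (2S)-2-hydroxy-3-(4-hydroxyphenyl)propanoate | COC(=O)[C@@H](O)Cc1ccc(O)cc1 | intermediate
6 | methyl (2S)-2-(benzyloxy)-3-[4-(benzyloxy)phenyl]propanoate | COC(=O)[C@@H](OCc1ccccc1)Cc1ccc(OCc2ccccc2)cc1 | intermediate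
7 | [(2S)-2-(benzyloxy)-3-[4-(benzyloxy)phenyl]-1-methoxypropoxy]bis(2-methylpropyl)alumane (hemiacetal carbon undefined) | COC(O[Al](CC(C)C)CC(C)C)[C@@H](OCc1ccccc1)Cc1ccc(OCc2ccccc2)cc1 | intermediate
8 | (2S)-2-(benzyloxy)-3-[4-(benzyloxy)phenyl]propanal | O=C[C@@H](OCc1ccccc1)Cc1ccc(OCc2ccccc2)cc1 | intermediate
9 | trans-1-methoxy-3-(trimethylsilyloxy)buta-1,3-diene | CO/C=C/C(=C)O[Si](C)(C)C | starting material
10 | (2S)-2-[(1S)-1-(benzyloxy)-2-[4-(benzyloxy)phenyl]ethyl]-6-methoxy-4-(trimethylsilyloxy)-3,6-dihydro-2H-pyran (acetal carbon undefined) | COC1C=C(O[Si](C)(C)C)C[C@@H]([C@@H](OCc2ccccc2)Cc2ccc(OCc3ccccc3)cc2)O1 | intermediate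
11 | (2S)-2-[(1S)-1-(benzyloxy)-2-[4-(benzyloxy)phenyl]ethyl]-2,3-dihydro-4H-pyran-4-one | O=C1C=CO[C@H]([C@@H](OCc2ccccc2)Cc2ccc(OCc3ccccc3)cc2)C1 | intermediate
12 | [4-(benzyloxy)-3-methoxyphenyl]boronic acid | COc1cc(B(O)O)ccc1OCc1ccccc1 | starting material
13 | (2S,6S)-2-[4-(benzyloxy)-3-methoxyphenyl]-6-[(1S)-1-(benzyloxy)-2-[4-(benzyloxy)phenyl]ethyl]oxan-4-one | COc1cc([C@@H]2CC(=O)C[C@@H]([C@@H](OCc3ccccc3)Cc3ccc(OCc4ccccc4)cc3)O2)ccc1OCc1ccccc1 | intermediate
14 | (2S,4S,6S)-2-[4-(benzyloxy)-3-methoxyphenyl]-6-[(1S)-1-(benzyloxy)-2-[4-(benzyloxy)phenyl]ethyl]oxan-4-ol | COc1cc([C@@H]2C[C@H](O)C[C@@H]([C@@H](OCc3ccccc3)Cc3ccc(OCc4ccccc4)cc3)O2)ccc1OCc1ccccc1 | intermediate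
15 | (2S,4S,6S)-2-(4-hydroxy-3-methoxyphenyl)-6-[(1S)-1-hydroxy-2-(4-hydroxyphenyl)ethyl]oxan-4-ol | COc1cc([C@@H]2C[C@H](O)C[C@@H]([C@@H](O)Cc3ccc(O)cc3)O2)ccc1O | target

## Step count and least certain steps

Total step count: 8. Longest linear sequence: 8 steps (1 to 15); 9 and 12 are purchased.

**Step 5 (key step).** The most likely failure is incomplete diastereofacial control. MgBr2 is the mildest Lewis acid that diene 9 tolerates, and if the chelate is partly opened by competing donors the open, Felkin–Anh-type transition state gives the C6 epimer. Epimerisation of 8 before it reacts would add to the loss. The fallback separates C–C bond formation from ring closure, so that a stronger chelating Lewis acid can be used. It sets out from 8: TiCl4-chelated Mukaiyama aldol addition (CH2Cl2, −78 °C) of 2-(trimethylsilyloxy)buta-1,3-diene F1, a nucleophile that survives TiCl4, should give the syn β-hydroxy vinyl ketone (5S,6S)-6-(benzyloxy)-7-[4-(benzyloxy)phenyl]-5-hydroxyhept-1-en-3-one F2. Wacker-type oxidative 6-endo cyclisation of this β-hydroxy enone (PdCl2 cat., CuCl, Na2HPO4, O2, 1,2-dimethoxyethane; divalent palladium re-oxidised by the copper/oxygen couple) then closes O1–C2 and returns to the route at 11.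

**Step 7.** The most likely failure is poor or reversed facial selectivity. Which chair of 13 reacts (aryl axial or side chain axial) is not fixed by the ring, and the two chairs lead to opposite C4 epimers (a Curtin–Hammett situation). The fallback sets the centre by substitution instead of by hydride delivery. It sets out from 13: the reduction is run with whichever hydride favours the epimer (2S,4R,6S)-2-[4-(benzyloxy)-3-methoxyphenyl]-6-[(1S)-1-(benzyloxy)-2-[4-(benzyloxy)phenyl]ethyl]oxan-4-ol F3. Mitsunobu reaction of F3 with 4-nitrobenzoic acid (PPh3, diisopropyl azodicarboxylate, THF) inverts C4 to give the (4S) 4-nitrobenzoate F4, and methanolysis (K2CO3, MeOH) returns to the route at 14.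

**Step 6.** The most likely failure is erosion of the 2,6-trans relationship through reversible ring opening of the β-alkoxy ketone (retro-oxa-Michael via the C3 enol, or ionisation at the electron-rich benzylic C2) in warm, weakly acidic aqueous medium. Protodeboronation of the electron-rich boronic acid is a second concern. The fallback is an irreversible, aprotic, low-temperature organocopper addition that sets out from 11. 1-(Benzyloxy)-4-bromo-2-methoxybenzene F5 is converted with Mg in THF into [4-(benzyloxy)-3-methoxyphenyl]magnesium bromide F6. Conjugate addition of F6 to 11 with CuBr·SMe2 (monovalent copper, 20 mol %) and Me3SiCl at −78 °C traps the enolate as the trans silyl enol ether F7, which cannot ring-open. Cold buffered hydrolysis (dilute aqueous citric acid, 0 °C) returns to the route at 13.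

**Step 4.** The most likely failure is over-reduction to the primary alcohol, with partial epimerisation of the α-benzyloxy aldehyde during work-up. The fallback replaces the partial reduction by a full reduction and a separate mild oxidation. It sets out from 6: LiBH4 (THF, MeOH) gives (2S)-2-(benzyloxy)-3-[4-(benzyloxy)phenyl]propan-1-ol F8. Parikh–Doering oxidation (SO3·pyridine, DMSO, i-Pr2NEt, 0 °C) returns to the route at 8, which is again used at once.

## Further compounds

F1 | step 5 | 2-(trimethylsilyloxy)buta-1,3-diene | C=CC(=C)O[Si](C)(C)C
F2 | step 5 | (5S,6S)-6-(benzyloxy)-7-[4-(benzyloxy)phenyl]-5-hydroxyhept-1-en-3-one | C=CC(=O)C[C@H](O)[C@@H](OCc1ccccc1)Cc1ccc(OCc2ccccc2)cc1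
F3 | step 7 | (2S,4R,6S)-2-[4-(benzyloxy)-3-methoxyphenyl]-6-[(1S)-1-(benzyloxy)-2-[4-(benzyloxy)phenyl]ethyl]oxan-4-ol | COc1cc([C@@H]2C[C@@H](O)C[C@@H]([C@@H](OCc3ccccc3)Cc3ccc(OCc4ccccc4)cc3)O2)ccc1OCc1ccccc1
F4 | step 7 | (2S,4S,6S)-2-[4-(benzyloxy)-3-methoxyphenyl]-6-[(1S)-1-(benzyloxy)-2-[4-(benzyloxy)phenyl]ethyl]oxan-4-yl 4-nitrobenzoate | COc1cc([C@@H]2C[C@H](OC(=O)c3ccc(cc3)[N+](=O)[O-])C[C@@H]([C@@H](OCc3ccccc3)Cc3ccc(OCc4ccccc4)cc3)O2)ccc1OCc1ccccc1
F5 | step 6 | 1-(benzyloxy)-4-bromo-2-methoxybenzene | COc1cc(Br)ccc1OCc1ccccc1
F6 | step 6 | [4-(benzyloxy)-3-methoxyphenyl]magnesium bromide | COc1cc([Mg]Br)ccc1OCc1ccccc1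
F7 | step 6 | {[(2S,6S)-6-[4-(benzyloxy)-3-methoxyphenyl]-2-[(1S)-1-(benzyloxy)-2-[4-(benzyloxy)phenyl]ethyl]-3,6-dihydro-2H-pyran-4-yl]oxy}trimethylsilane | COc1cc([C@@H]2C=C(O[Si](C)(C)C)C[C@@H]([C@@H](OCc3ccccc3)Cc3ccc(OCc4ccccc4)cc3)O2)ccc1OCc1ccccc1
F8 | step 4 | (2S)-2-(benzyloxy)-3-[4-(benzyloxy)phenyl]propan-1-ol | OC[C@@H](OCc1ccccc1)Cc1ccc(OCc2ccccc2)cc1
A1 | alternative 1 | (5R,6S)-5-[4-(benzyloxy)-3-methoxyphenyl]-6-ethenyl-1,4-dioxan-2-one | COc1cc([C@H]2OCC(=O)O[C@H]2C=C)ccc1OCc1ccccc1
A2 | alternative 1 | (2S,6S)-6-[4-(benzyloxy)-3-methoxyphenyl]-3,6-dihydro-2H-pyran-2-carboxylic acid | COc1cc([C@@H]2C=CC[C@@H](C(=O)O)O2)ccc1OCc1ccccc1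
A3 | alternative 2 | (3S)-3-[4-(benzyloxy)-3-methoxyphenyl]-3-[(tert-butyldimethylsilyl)oxy]propanal oxime | COc1cc([C@@H](O[Si](C)(C)C(C)(C)C)CC=NO)ccc1OCc1ccccc1
A4 | alternative 2 | (3S)-3-[4-(benzyloxy)-3-methoxyphenyl]-3-[(tert-butyldimethylsilyl)oxy]propanenitrile oxide | COc1cc([C@@H](O[Si](C)(C)C(C)(C)C)CC#[N+][O-])ccc1OCc1ccccc1
A5 | alternative 2 | 1-(benzyloxy)-4-[(2S)-2-(benzyloxy)but-3-en-1-yl]benzene | C=C[C@@H](OCc1ccccc1)Cc1ccc(OCc2ccccc2)cc1
A6 | alternative 2 | (5R)-5-[(1S)-1-(benzyloxy)-2-[4-(benzyloxy)phenyl]ethyl]-3-[(2S)-2-[4-(benzyloxy)-3-methoxyphenyl]-2-[(tert-butyldimethylsilyl)oxy]ethyl]-4,5-dihydro-1,2-oxazole | COc1cc([C@@H](O[Si](C)(C)C(C)(C)C)CC2=NO[C@H](C2)[C@@H](OCc2ccccc2)Cc2ccc(OCc3ccccc3)cc2)ccc1OCc1ccccc1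
A7 | alternative 3 | tert-butyl(1,3-dithian-2-yl)dimethylsilane | CC(C)(C)[Si](C)(C)C1SCCCS1
A8 | alternative 3 | (2R)-2-[4-(benzyloxy)-3-methoxyphenyl]oxirane | COc1cc([C@@H]2CO2)ccc1OCc1ccccc1
A9 | alternative 3 | (2R)-2-[(1S)-1-(benzyloxy)-2-[4-(benzyloxy)phenyl]ethyl]oxirane | C1O[C@H]1[C@@H](OCc1ccccc1)Cc1ccc(OCc2ccccc2)cc1
A10 | alternative 3 | 2-[(2S)-2-[4-(benzyloxy)-3-methoxyphenyl]-2-[(tert-butyldimethylsilyl)oxy]ethyl]-2-[(2R,3S)-3-(benzyloxy)-4-[4-(benzyloxy)phenyl]-2-hydroxybutyl]-1,3-dithiane | COc1cc([C@@H](O[Si](C)(C)C(C)(C)C)CC2(C[C@@H](O)[C@@H](OCc3ccccc3)Cc3ccc(OCc4ccccc4)cc3)SCCCS2)ccc1OCc1ccccc1
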